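**Plan**
Locants: ring A = C1, C2 (OH), C3 (O-acyl), C4 (CH3), C5 (CH3), C10; ring B = C5, C6, C7 (enol OH), C8 (C=O), C9, C10; side chain C1′–C8′.
Cuts, in retrosynthetic order: C3–O (ester, made together with the C2 OH from a 2,3-epoxide and the free dienoic acid); the C7 oxygen; C8–C9 of ring B (to a monocyclic acid chloride carrying an exocyclic C10=C9 methylene); C9=C10, C5–C6 and C4–CH3 (to a 2-methylcyclohexenone ketal); C4′=C5′ of the side chain.
Forward: ring A is bought; conjugate methylation/allylation, methylenation and chain oxidation give the keto acid; ring B is closed by acylation of the alkene; ring B is oxidised to the diosphenol, ring A is taken to its epoxide, and the side-chain acid is joined last by opening that epoxide.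
Enabling feature: the exocyclic C10=C9 alkene on ring A is 1,1-disubstituted and tied to the acyl carbon C8 through quaternary C5 (C5–C6–C7–C8), so C9 attacks C8 in a six-membered endo closure that passes through a tertiary C10 cation and ends as the C9=C10 enone.
Stereochemistry: C4 from ligand control in a copper-catalysed conjugate addition, C5 from enolate allylation anti to the C4 methyl, C3 and C2 from the ring-A chair that the new sp2 C10 locks (hydride and peracid arrive anti to the axial C5 methyl, the epoxide then opens trans-diaxially), C6′ from (S)-2-methylbutan-1-ol.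

Key step: step 6

Remark: 1 is taken as a catalogue ketone (otherwise one step, LiN(iPr)2/MeI, from 1,4-dioxaspiro[4.5]decan-8-one); locants in the Why lines are the skeleton locants of the plan, while compound names carry their own IUPAC locants.

Step 1
Reactants: 1 7-methyl-1,4-dioxaspiro[4.5]decan-8-one (racemic)
Product: 3 7-methyl-1,4-dioxaspiro[4.5]dec-6-en-8-one, via silyl enol ether 2 (not isolated)
Conditions: Me3SiCl, Et3N, DMF, 130 °C; then Pd(OAc)2 (10 mol %), O2 (1 atm), DMSO, 60 °C
Reagents that add atoms: none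
Why: Silylation under equilibrating conditions should favour the more substituted enol ether, and its Saegusa–Ito dehydrogenation should then place the double bond on the methyl-bearing side; no stereocentre is formed and the old one is erased.

Step 2
Reactants: 3 7-methyl-1,4-dioxaspiro[4.5]dec-6-en-8-one
Product: 5 (6R,7R)-6,7-dimethyl-7-(prop-2-en-1-yl)-1,4-dioxaspiro[4.5]decan-8-one, via aluminium enolate 4 (not isolated)
Conditions: Me3Al, copper thiophene-2-carboxylate Cu(O2CC4H3S) (5 mol %), O,O′-(1,1′-binaphthyl-2,2′-diyl) N,N-bis(1-phenylethyl)phosphoramidite (10 mol %, the enantiomer that gives the 6R adduct), Et2O, −30 °C; then MeLi, DMPU, allyl bromide, THF, −30 °C → rt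
Reagents that add atoms: trimethylaluminium, C[Al](C)C; allyl bromide, C=CCBr
Why: A copper-catalysed asymmetric conjugate addition of Me3Al to an α-substituted cyclohexenone should set C4 under ligand control, and alkylation of the enolate (as its lithium aluminate) should bring allyl in anti to the new vicinal methyl, which A(1,2) strain holds pseudoaxial, so the two methyls end cis.

Step 3
Reactants: 5 (6R,7R)-6,7-dimethyl-7-(prop-2-en-1-yl)-1,4-dioxaspiro[4.5]decan-8-one
Product: 6 (6R,7R)-6,7-dimethyl-8-methylidene-7-(prop-2-en-1-yl)-1,4-dioxaspiro[4.5]decane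
Conditions: Ph3PCH3Br, KOtBu, toluene, 90 °C
Reagents that add atoms: methyltriphenylphosphonium bromide, C[P+](c1ccccc1)(c1ccccc1)c1ccccc1.[Br-]
Why: Wittig methylenation of a hindered ketone whose only α-stereocentre is quaternary, with ketal and allyl group inert to the ylide, should install C9 without touching C4 or C5.

Step 4
Reactants: 6 (6R,7R)-6,7-dimethyl-8-methylidene-7-(prop-2-en-1-yl)-1,4-dioxaspiro[4.5]decane
Product: 8 3-[(6R,7R)-6,7-dimethyl-8-methylidene-1,4-dioxaspiro[4.5]decan-7-yl]propan-1-ol, via alkylborane 7 (not isolated)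
Conditions: 9-borabicyclo[3.3.1]nonane (9-BBN), THF, 0 °C → rt; then NaOH, H2O2, H2O, 0 °C
Reagents that add atoms: hydrogen peroxide, OO
Why: Hydroboration–oxidation with the bulky 9-BBN should select the monosubstituted allyl alkene over the neopentyl-type 1,1-disubstituted methylene and give the anti-Markovnikov primary alcohol (C8).

Step 5
Reactants: 8 3-[(6R,7R)-6,7-dimethyl-8-methylidene-1,4-dioxaspiro[4.5]decan-7-yl]propan-1-ol
Product: 11 3-[(1R,2R)-1,2-dimethyl-6-methylidene-3-oxocyclohexyl]propanoic acid, via ketal aldehyde 9 (not isolated), via ketal acid 10 (not isolated)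
Conditions: CrO3, H2SO4, H2O, acetone, 0 °C → rt
Reagents that add atoms: water, O
Why: Jones oxidation should take the primary alcohol through the aldehyde hydrate to the acid while the aqueous acid hydrolyses the dioxolane, the short cold exposure being chosen so that the C4 centre next to the freed C3 ketone does not epimerise.

Step 6
Reactants: 11 3-[(1R,2R)-1,2-dimethyl-6-methylidene-3-oxocyclohexyl]propanoic acid
Product: 14 (4aR,5R)-4a,5-dimethyl-4,4a,7,8-tetrahydronaphthalene-2,6(3H,5H)-dione, via acid chloride 12 (not isolated), via chloro ketone 13 (not isolated)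
Conditions: 1-chloro-N,N,2-trimethylprop-1-en-1-amine, CH2Cl2, 0 °C; SnCl4, CH2Cl2, −78 °C; then Et3N, −78 → 0 °C
Reagents that add atoms: none
Why: The acid chloride is ionised by SnCl4 to an acylium ion whose carbon C8 is attacked by the terminal carbon C9 of the exocyclic C10=C9 alkene, the tertiary C10 cation is captured by chloride, and Et3N then removes HCl (E1cB through the C9 enolate) to give the conjugated C9=C10 enone. The closest known reaction type is the Lewis-acid acylation of alkenes by acid chlorides (aliphatic Friedel–Crafts or Darzens–Nenitzescu acylation), a classical way to cyclise olefinic acids to cyclohexenones. Ring B, the only ring formed, is closed in the 6-endo-trig mode at the alkene. No stereocentre is created that survives: C10 ends sp2, the transient C–Cl centre is eliminated, and C4 and C5 pass through unchanged. The step needs Markovnikov regioselectivity (bond to C9, not 5-exo to C10, which would leave a primary cation), secured by the 1,1-disubstitution of the alkene and the C5–C6–C7–C8 tether, and it needs the C3 ketone to stay out and the C5 methyl not to shift to the C10 cation, which low temperature and fast chloride capture should secure. With C10 now sp2 and shared with ring B, C6 can only be equatorial on ring A, so ring A is fixed in the chair with the C5 methyl axial that all later stereocontrolled steps use.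

Step 7
Reactants: 14 (4aR,5R)-4a,5-dimethyl-4,4a,7,8-tetrahydronaphthalene-2,6(3H,5H)-dione
Product: 15 (4aR,5R,6S)-6-hydroxy-4a,5-dimethyl-4,4a,5,6,7,8-hexahydronaphthalen-2(3H)-one
Conditions: NaBH4 (0.3 equiv), EtOH, −20 °C
Reagents that add atoms: none
Why: Chemoselective borohydride reduction of a saturated ketone beside a conjugated one, with hydride arriving on the ring-A face opposite the axial C5 methyl, should give the axial C3 alcohol cis to both methyls.

Step 8
Reactants: 15 (4aR,5R,6S)-6-hydroxy-4a,5-dimethyl-4,4a,5,6,7,8-hexahydronaphthalen-2(3H)-one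
Product: 17 (4aR,5S)-4a,5-dimethyl-4,4a,5,8-tetrahydronaphthalen-2(3H)-one, via sulfamate ester 16 (not isolated)
Conditions: methyl N-(triethylammoniosulfonyl)carbamate, toluene, 60 °C
Reagents that add atoms: none
Why: Burgess dehydration is a syn elimination through the sulfamate ester, and since the only hydrogen syn to the C3 oxygen sits on C2 (C4 carries its methyl on that face) the C2=C3 alkene should form alone, under neutral conditions that do not move the skipped double bond into conjugation.

Step 9
Reactants: 17 (4aR,5S)-4a,5-dimethyl-4,4a,5,8-tetrahydronaphthalen-2(3H)-one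
Product: 18 (4aR,5R,6S,7R)-6,7-epoxy-4a,5-dimethyl-4,4a,5,6,7,8-hexahydronaphthalen-2(3H)-one
Conditions: mCPBA, NaHCO3, CH2Cl2, 0 °C
Reagents that add atoms: mCPBA, OOC(=O)c1cccc(Cl)c1
Why: Prilezhaev epoxidation should touch only the isolated cis-alkene (the enone is electron-poor) and come from the face opposite the axial C5 methyl of the locked ring A, which sets both epoxide carbons trans to the methyls.

Step 10
Reactants: 18 (4aR,5R,6S,7R)-6,7-epoxy-4a,5-dimethyl-4,4a,5,6,7,8-hexahydronaphthalen-2(3H)-one
Product: 20 (4aR,5R,6S,7R)-6,7-epoxy-3-hydroxy-4a,5-dimethyl-4,4a,5,6,7,8-hexahydronaphthalen-2(3H)-one (both epimers at IUPAC C-3), via potassium enolate 19 (not isolated)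
Conditions: KN(SiMe3)2, THF, −78 °C; then 2-(phenylsulfonyl)-3-phenyloxaziridine, −78 °C; AcOH quench
Reagents that add atoms: 2-(phenylsulfonyl)-3-phenyloxaziridine, O=S(=O)(c1ccccc1)N1OC1c1ccccc1
Why: Kinetic α′-deprotonation of the enone at C7 and electrophilic enolate hydroxylation by the N-sulfonyloxaziridine should oxygenate C7 without γ-deprotonation at C1 (which would open the epoxide); the new centre is uncontrolled and is erased in the next step.

Step 11
Reactants: 20 (4aR,5R,6S,7R)-6,7-epoxy-3-hydroxy-4a,5-dimethyl-4,4a,5,6,7,8-hexahydronaphthalen-2(3H)-one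
Product: 22 (4aS,5R,6S,7R)-6,7-epoxy-3-hydroxy-4a,5-dimethyl-5,6,7,8-tetrahydronaphthalen-2(4aH)-one, via diketone 21 (not isolated)
Conditions: 1,1,1-triacetoxy-1,1-dihydro-1,2-benziodoxol-3(1H)-one, NaHCO3, CH2Cl2, 0 °C → rt
Reagents that add atoms: none
Why: Periodinane oxidation of the acyloin gives the 1,2-diketone, which should enolise toward C6 to the cross-conjugated diosphenol of the natural product; no centre changes (the C5 descriptor changes by priority only).

Step 12
Reactants: 23 (S)-2-methylbutan-1-ol; 24 ethyl (2E)-4-(diethoxyphosphoryl)but-2-enoate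
Product: 26 ethyl (2E,4E,6S)-6-methylocta-2,4-dienoate, via aldehyde 25 (not isolated)
Conditions: TEMPO (cat.), PhI(OAc)2, CH2Cl2, rt; washed and dried solution added to 24 and LiN(SiMe3)2, THF, −78 → 0 °C
Reagents that add atoms: none
Why: Oxoammonium (TEMPO) oxidation should give the α-chiral aldehyde without epimerisation and the Horner–Wadsworth–Emmons reaction of the vinylogous phosphonate should deliver the (2E,4E)-dienoate; C6′ comes from the chiral pool.

Step 13
Reactants: 26 ethyl (2E,4E,6S)-6-methylocta-2,4-dienoate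
Product: 27 (2E,4E,6S)-6-methylocta-2,4-dienoic acid
Conditions: LiOH, THF/MeOH/H2O, rt; then HCl (aq)
Reagents that add atoms: lithium hydroxide, [Li+].[OH-]
Why: Ester saponification, which should leave the diene geometry and the remote stereocentre untouched.

Step 14
Reactants: 22 (4aS,5R,6S,7R)-6,7-epoxy-3-hydroxy-4a,5-dimethyl-5,6,7,8-tetrahydronaphthalen-2(4aH)-one; 27 (2E,4E,6S)-6-methylocta-2,4-dienoic acid
Product: 28 septeremophilane G, (1R,2R,3R,8aS)-3,7-dihydroxy-1,8a-dimethyl-6-oxo-1,2,3,4,6,8a-hexahydronaphthalen-2-yl (2E,4E,6S)-6-methylocta-2,4-dienoate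
Conditions: 27 (5 equiv), toluene, 90 °C
Reagents that add atoms: none
Why: Acid-promoted trans-diaxial epoxide opening, in which the carboxylic acid should attack C3 anti to the epoxide oxygen along the axial direction of the locked ring-A chair (attack at C2 would need a twist-boat), puts the ester on C3 cis to the methyls and leaves the axial C2 hydroxyl free, with no protecting group and no acyl migration across the trans-diaxial pair.

**Compound list**
1 | 7-methyl-1,4-dioxaspiro[4.5]decan-8-one (racemic) | CC1CC2(CCC1=O)OCCO2 | starting material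
2 | trimethyl[(7-methyl-1,4-dioxaspiro[4.5]dec-7-en-8-yl)oxy]silane | CC1=C(O[Si](C)(C)C)CCC2(C1)OCCO2 | intermediate
3 | 7-methyl-1,4-dioxaspiro[4.5]dec-6-en-8-one | CC1=CC2(CCC1=O)OCCO2 | intermediate
4 | {[(6R)-6,7-dimethyl-1,4-dioxaspiro[4.5]dec-7-en-8-yl]oxy}dimethylaluminium | C[Al](C)OC1=C(C)[C@@H](C)C2(OCCO2)CC1 | intermediate
5 | (6R,7R)-6,7-dimethyl-7-(prop-2-en-1-yl)-1,4-dioxaspiro[4.5]decan-8-one | O=C1CCC2(OCCO2)[C@H](C)[C@@]1(C)CC=C | intermediate
6 | (6R,7R)-6,7-dimethyl-8-methylidene-7-(prop-2-en-1-yl)-1,4-dioxaspiro[4.5]decane | C=C1CCC2(OCCO2)[C@H](C)[C@@]1(C)CC=C | intermediate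
7 | 9-{3-[(6R,7R)-6,7-dimethyl-8-methylidene-1,4-dioxaspiro[4.5]decan-7-yl]propyl}-9-borabicyclo[3.3.1]nonane | C=C1CCC2(OCCO2)[C@H](C)[C@@]1(C)CCCB1C2CCCC1CCC2 | intermediate
8 | 3-[(6R,7R)-6,7-dimethyl-8-methylidene-1,4-dioxaspiro[4.5]decan-7-yl]propan-1-ol | C=C1CCC2(OCCO2)[C@H](C)[C@@]1(C)CCCO | intermediate
9 | 3-[(6R,7R)-6,7-dimethyl-8-methylidene-1,4-dioxaspiro[4.5]decan-7-yl]propanal | C=C1CCC2(OCCO2)[C@H](C)[C@@]1(C)CCC=O | intermediate
10 | 3-[(6R,7R)-6,7-dimethyl-8-methylidene-1,4-dioxaspiro[4.5]decan-7-yl]propanoic acid | C=C1CCC2(OCCO2)[C@H](C)[C@@]1(C)CCC(=O)O | intermediate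
11 | 3-[(1R,2R)-1,2-dimethyl-6-methylidene-3-oxocyclohexyl]propanoic acid | C=C1CCC(=O)[C@H](C)[C@@]1(C)CCC(=O)O | intermediate
12 | 3-[(1R,2R)-1,2-dimethyl-6-methylidene-3-oxocyclohexyl]propanoyl chloride | C=C1CCC(=O)[C@H](C)[C@@]1(C)CCC(=O)Cl | intermediate
13 | (4aR,5R)-8a-chloro-4a,5-dimethyloctahydronaphthalene-2,6(1H,3H)-dione (C-8a epimers) | O=C1CCC2(Cl)CC(=O)CC[C@]2(C)[C@H]1C | intermediate
14 | (4aR,5R)-4a,5-dimethyl-4,4a,7,8-tetrahydronaphthalene-2,6(3H,5H)-dione | O=C1CCC2=CC(=O)CC[C@]2(C)[C@H]1C | intermediate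
15 | (4aR,5R,6S)-6-hydroxy-4a,5-dimethyl-4,4a,5,6,7,8-hexahydronaphthalen-2(3H)-one | O[C@H]1CCC2=CC(=O)CC[C@]2(C)[C@H]1C | intermediate
16 | triethylammonium (methoxycarbonyl){[(1R,2S,8aR)-1,8a-dimethyl-6-oxo-1,2,3,4,6,7,8,8a-octahydronaphthalen-2-yl]oxysulfonyl}azanide | COC(=O)[N-]S(=O)(=O)O[C@H]1CCC2=CC(=O)CC[C@]2(C)[C@H]1C.CC[NH+](CC)CC | intermediate
17 | (4aR,5S)-4a,5-dimethyl-4,4a,5,8-tetrahydronaphthalen-2(3H)-one | C[C@H]1C=CCC2=CC(=O)CC[C@]12C | intermediate
18 | (4aR,5R,6S,7R)-6,7-epoxy-4a,5-dimethyl-4,4a,5,6,7,8-hexahydronaphthalen-2(3H)-one | C[C@H]1[C@@H]2O[C@@H]2CC2=CC(=O)CC[C@]12C | intermediate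
19 | potassium enolate of 18 (cross-conjugated, O on IUPAC C-2, C2=C3) | C[C@H]1[C@@H]2O[C@@H]2CC2=CC([O-])=CC[C@]12C.[K+] | intermediate
20 | (4aR,5R,6S,7R)-6,7-epoxy-3-hydroxy-4a,5-dimethyl-4,4a,5,6,7,8-hexahydronaphthalen-2(3H)-one (C-3 epimers) | C[C@H]1[C@@H]2O[C@@H]2CC2=CC(=O)C(O)C[C@]12C | intermediate
21 | (4aR,5R,6S,7R)-6,7-epoxy-4a,5-dimethyl-4a,5,6,7,8-pentahydronaphthalene-2,3(4H)-dione (IUPAC 2,3-diketone) | C[C@H]1[C@@H]2O[C@@H]2CC2=CC(=O)C(=O)C[C@]12C | intermediate
22 | (4aS,5R,6S,7R)-6,7-epoxy-3-hydroxy-4a,5-dimethyl-5,6,7,8-tetrahydronaphthalen-2(4aH)-one | C[C@H]1[C@@H]2O[C@@H]2CC2=CC(=O)C(O)=C[C@]12C | intermediate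
23 | (S)-2-methylbutan-1-ol | CC[C@H](C)CO | starting material
24 | ethyl (2E)-4-(diethoxyphosphoryl)but-2-enoate | CCOC(=O)/C=C/CP(=O)(OCC)OCC | starting material
25 | (S)-2-methylbutanal | CC[C@H](C)C=O | intermediate
26 | ethyl (2E,4E,6S)-6-methylocta-2,4-dienoate | CC[C@H](C)/C=C/C=C/C(=O)OCC | intermediate
27 | (2E,4E,6S)-6-methylocta-2,4-dienoic acid | CC[C@H](C)/C=C/C=C/C(=O)O | intermediate
28 | septeremophilane G, (1R,2R,3R,8aS)-3,7-dihydroxy-1,8a-dimethyl-6-oxo-1,2,3,4,6,8a-hexahydronaphthalen-2-yl (2E,4E,6S)-6-methylocta-2,4-dienoate | CC[C@H](C)/C=C/C=C/C(=O)O[C@H]1[C@H](O)CC2=CC(=O)C(O)=C[C@]2(C)[C@H]1C | target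

**Count and risks**
Total step count: 14. Longest linear sequence: 12 steps (steps 1–11 and 14); steps 12–13 make the side chain in parallel.

Step 14 (most at risk). The weakly nucleophilic conjugated acid must attack C3, which is syn-axial to the C5 methyl and next to the C4 methyl, so the opening may stall or be overtaken by acid-induced rearrangement of the epoxide. Fallback: from 22, aqueous HClO4 in THF should open the epoxide with water in the same trans-diaxial sense to the diol F1. Et3SiCl (2.2 equiv) and imidazole should then silylate the enol OH and the unhindered C2 OH to give the bis-silyl ether F2 with C3 OH free. Acid 27 is converted with oxalyl chloride into the acid chloride F3, which acylates F2 at C3 (pyridine, DMAP, CH2Cl2) to the silylated ester F4. HF·pyridine removes both silyl groups and returns to 28.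

Step 8. The axial sulfamate may ionise instead of eliminating, with hydride or methyl shift from C4 or C5, or the product may drift into conjugation on prolonged heating. Fallback: from 15, KN(SiMe3)2 (1 equiv, −78 °C), CS2 and MeI should give the S-methyl xanthate F5, whose Chugaev pyrolysis (180 °C) is a concerted syn elimination with the same single syn hydrogen and returns to 17.

Step 2. Enantioselection and conversion in the conjugate addition to an α-methyl enone flanked by a ketal may be insufficient, and the allylation may not be fully anti. Fallback: from 3, Me2CuLi (Et2O, −78 °C) followed by allyl bromide/DMPU should give the same relative configuration as a racemate, that is 5 together with its enantiomer F6. Preparative chromatography on a chiral stationary phase separates them and returns to 5.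

**Further compounds**
F1 | step 14 | (4aS,5R,6R,7R)-3,6,7-trihydroxy-4a,5-dimethyl-5,6,7,8-tetrahydronaphthalen-2(4aH)-one | O[C@H]1[C@H](O)CC2=CC(=O)C(O)=C[C@]2(C)[C@H]1C
F2 | step 14 | (4aS,5R,6R,7R)-6-hydroxy-4a,5-dimethyl-3,7-bis[(triethylsilyl)oxy]-5,6,7,8-tetrahydronaphthalen-2(4aH)-one | O[C@H]1[C@H](O[Si](CC)(CC)CC)CC2=CC(=O)C(O[Si](CC)(CC)CC)=C[C@]2(C)[C@H]1C
F3 | step 14 | (2E,4E,6S)-6-methylocta-2,4-dienoyl chloride | CC[C@H](C)/C=C/C=C/C(=O)Cl
F4 | step 14 | (1R,2R,3R,8aS)-1,8a-dimethyl-6-oxo-3,7-bis[(triethylsilyl)oxy]-1,2,3,4,6,8a-hexahydronaphthalen-2-yl (2E,4E,6S)-6-methylocta-2,4-dienoate | CC[C@H](C)/C=C/C=C/C(=O)O[C@H]1[C@H](O[Si](CC)(CC)CC)CC2=CC(=O)C(O[Si](CC)(CC)CC)=C[C@]2(C)[C@H]1C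
F5 | step 8 | O-[(1R,2S,8aR)-1,8a-dimethyl-6-oxo-1,2,3,4,6,7,8,8a-octahydronaphthalen-2-yl] S-methyl carbonodithioate | CSC(=S)O[C@H]1CCC2=CC(=O)CC[C@]2(C)[C@H]1C
F6 | step 2 | (6S,7S)-6,7-dimethyl-7-(prop-2-en-1-yl)-1,4-dioxaspiro[4.5]decan-8-one | O=C1CCC2(OCCO2)[C@@H](C)[C@]1(C)CC=C
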